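The ten-membered carbocycle is disconnected at C7–C8 (germacrane numbering), the bond joining the lactone β-carbon to the carbinol carbon that bears the chlorohydrin ester. The feature exploited is the homoallylic alcohol pattern C8(O)–C7–C11=C13 spanning the carbocycle and the α-methylene-γ-lactone ring: it is what an allylmetal leaves behind when it adds to an aldehyde through its far end. One intramolecular Nozaki–Hiyama–Kishi allylation therefore closes the ten-membered ring, sets C7 and C8 and creates the exocyclic methylene. Its precursor is an open chain: a C8 aldehyde linked through the C1=C10 enoate and the 4,5-epoxide to a 3-(bromomethyl)butenolide that already holds C6.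

Key step: step 16

Remark (numbering): germacranolide numbering is used throughout: C1=C10 ring enoate (C14 its ester carbon), C4/C5 epoxide (C15 the methyl), C6 lactone oxygen carbon, C7, C8 (chlorohydrin ester), C9 (acetate), C11=C13 methylene, C12 lactone carbonyl.
Remark (stereochemistry): the target is read as 4R,5R,6S,7R,8R,9S with a (2R,3S)-3-chloro-2-hydroxy-2-methylbutanoate and with C2 and C9 cis on C1=C10; CIP letters of intermediates change with the substituents although the spatial arrangement is kept.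
Remark (materials): compounds 1, 6, 7, 19 and 26 and all reagents are assumed to be commercially available.

Step 1
Reactants: 1 geranyl acetate
Product: 3 (2E)-3-methyl-6-oxohex-2-en-1-yl acetate, via secondary ozonide 2 (not isolated)
Conditions: O3 (1.0 equiv), CH2Cl2/pyridine, −78 °C; then Me2S, −78 °C → rt
Reagents that add atoms: ozone, [O-][O+]=O
Why: Ozonolysis with reductive work-up; the electron-rich 6,7-alkene should react well before the 2,3-alkene, which is deactivated by the allylic acetate, and no stereocentre is involved.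

Step 2
Reactants: 3 (2E)-3-methyl-6-oxohex-2-en-1-yl acetate
Product: 5 (2E)-3-methylhept-2-en-6-yn-1-ol, via alkynyl acetate 4 (not isolated)
Conditions: dimethyl (1-diazo-2-oxopropyl)phosphonate, K2CO3, MeOH, 0 °C → rt
Reagents that add atoms: dimethyl (1-diazo-2-oxopropyl)phosphonate, COP(=O)(OC)C(=[N+]=[N-])C(C)=O
Why: Seyferth–Gilbert homologation in the Ohira–Bestmann variant turns the aldehyde into the terminal alkyne (the new carbon is C10), and the same K2CO3/MeOH should transesterify the allylic acetate to the free alcohol.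

Step 3
Reactants: 6 2-chloro-N-methoxy-N-methylacetamide; 7 4-methoxybenzyl alcohol
Product: 8 N-methoxy-2-[(4-methoxybenzyl)oxy]-N-methylacetamide
Conditions: NaH, THF, 0 °C → rt
Reagents that add atoms: none
Why: Williamson ether synthesis; the alkoxide should displace the activated α-chloride by SN2 faster than it attacks the amide carbonyl.

Step 4
Reactants: 5 (2E)-3-methylhept-2-en-6-yn-1-ol; 8 N-methoxy-2-[(4-methoxybenzyl)oxy]-N-methylacetamide
Product: 10 (7E)-9-hydroxy-1-[(4-methoxybenzyl)oxy]-7-methylnon-7-en-3-yn-2-one, via dilithium alkoxide acetylide 9 (not isolated)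
Conditions: n-BuLi (2.1 equiv), THF, −78 → −20 °C; then 8, −78 → 0 °C; H2O
Reagents that add atoms: none
Why: Weinreb ketone synthesis; the lithium acetylide adds to the amide to give a chelated tetrahedral intermediate that collapses to the ynone only on work-up, while the lithium alkoxide is a spectator.

Step 5
Reactants: 10 (7E)-9-hydroxy-1-[(4-methoxybenzyl)oxy]-7-methylnon-7-en-3-yn-2-one
Product: 11 (2E,8S)-9-[(4-methoxybenzyl)oxy]-3-methylnon-2-en-6-yne-1,8-diol
Conditions: RuCl[(R,R)-TsDPEN](p-cymene) (2 mol %), i-PrOH, rt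
Reagents that add atoms: none
Why: Noyori asymmetric transfer hydrogenation of an alkynyl ketone; the catalyst distinguishes the alkynyl from the sp3 side, and the (R,R)-ligand should deliver hydride to the face that makes C9 (S) (the descriptor is S because CH2O outranks the alkynyl carbon).

Step 6
Reactants: 11 (2E,8S)-9-[(4-methoxybenzyl)oxy]-3-methylnon-2-en-6-yne-1,8-diol
Product: 13 (2E,6E,8R)-7-iodo-9-[(4-methoxybenzyl)oxy]-3-methylnona-2,6-diene-1,8-diol, via alkenylmagnesium chloride 12 (not isolated)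
Conditions: i-BuMgCl (4 equiv), Cp2TiCl2 (10 mol %), Et2O, 0 °C → rt; then iodine, THF, −78 → 0 °C
Reagents that add atoms: iodine, [I][I]
Why: Titanocene-catalysed hydromagnesiation of a propargylic alkoxide is a syn addition that places magnesium on the carbon next to the carbinol (C10), and iodinolysis with retention then fixes H1 cis to iodine, that is C2 cis to C9, the geometry of the target enoate.

Step 7
Reactants: 13 (2E,6E,8R)-7-iodo-9-[(4-methoxybenzyl)oxy]-3-methylnona-2,6-diene-1,8-diol
Product: 14 methyl (2E,6E)-8-hydroxy-2-{(1S)-1-hydroxy-2-[(4-methoxybenzyl)oxy]ethyl}-6-methylocta-2,6-dienoate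
Conditions: PdCl2(PPh3)2 (5 mol %), CO (1 atm), Et3N, MeOH/DMF, 50 °C
Reagents that add atoms: carbon monoxide, [C-]#[O+]; methanol, CO
Why: Palladium-catalysed methoxycarbonylation of an alkenyl iodide (oxidative addition, CO insertion, methanolysis) proceeds with retention of the alkene geometry, and methanol as solvent should outcompete the neighbouring hydroxyl for the acylpalladium.

Step 8
Reactants: 14 methyl (2E,6E)-8-hydroxy-2-{(1S)-1-hydroxy-2-[(4-methoxybenzyl)oxy]ethyl}-6-methylocta-2,6-dienoate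
Product: 15 methyl (2E,6E)-2-{(1S)-1-hydroxy-2-[(4-methoxybenzyl)oxy]ethyl}-6-methyl-8-oxoocta-2,6-dienoate
Conditions: TEMPO (10 mol %), PhI(OAc)2 (1.1 equiv), CH2Cl2, rt
Reagents that add atoms: none
Why: Oxoammonium (TEMPO) oxidation is selective for the primary allylic alcohol over the hindered secondary C9 carbinol next to the enoate, and should not isomerise the C4=C5 bond.

Step 9
Reactants: 15 methyl (2E,6E)-2-{(1S)-1-hydroxy-2-[(4-methoxybenzyl)oxy]ethyl}-6-methyl-8-oxoocta-2,6-dienoate
Product: 16 methyl (2E,6E)-2-{(1S)-2-[(4-methoxybenzyl)oxy]-1-[(triethylsilyl)oxy]ethyl}-6-methyl-8-oxoocta-2,6-dienoate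
Conditions: Et3SiCl, imidazole, DMF, 0 °C
Reagents that add atoms: chlorotriethylsilane, CC[Si](Cl)(CC)CC
Why: Silyl ether formation; the non-chelating triethylsilyl group is chosen so that C9 later directs the key addition in the Felkin–Anh sense.

Step 10
Reactants: 16 methyl (2E,6E)-2-{(1S)-2-[(4-methoxybenzyl)oxy]-1-[(triethylsilyl)oxy]ethyl}-6-methyl-8-oxoocta-2,6-dienoate
Product: 17 methyl (2E,6E,8S)-8-hydroxy-2-{(1S)-2-[(4-methoxybenzyl)oxy]-1-[(triethylsilyl)oxy]ethyl}-6-methyldeca-2,6,9-trienoate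
Conditions: (CH2=CH)2Zn (from CH2=CHMgBr and ZnCl2, salts removed with 1,4-dioxane), (−)-MIB (10 mol %), toluene, −20 → 0 °C
Reagents that add atoms: divinylzinc, C=C[Zn]C=C
Why: Amino-alcohol-catalysed enantioselective 1,2-addition of an alkenylzinc reagent to an aldehyde; the (−)-amino alcohol should direct the vinyl group to the Si face of the enal and so set C6 as (S), while the ester is inert to organozinc.

Step 11
Reactants: 17 methyl (2E,6E,8S)-8-hydroxy-2-{(1S)-2-[(4-methoxybenzyl)oxy]-1-[(triethylsilyl)oxy]ethyl}-6-methyldeca-2,6,9-trienoate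
Product: 18 methyl (2E)-5-{(2R,3R)-3-[(1S)-1-hydroxyprop-2-en-1-yl]-2-methyloxiran-2-yl}-2-{(1S)-2-[(4-methoxybenzyl)oxy]-1-[(triethylsilyl)oxy]ethyl}pent-2-enoate
Conditions: mCPBA (1.05 equiv), NaHCO3, CH2Cl2, 0 °C
Reagents that add atoms: 3-chloroperbenzoic acid, OOC(=O)c1cccc(Cl)c1
Why: Hydroxyl-directed Prilezhaev epoxidation; A(1,3) strain between C6 and the cis methyl on C4 fixes the carbinol conformation so that the hydrogen-bonded peracid should give the threo epoxy alcohol (4R,5R), and the trisubstituted alkene is far more nucleophilic than the vinyl group or the enoate.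

Step 12
Reactants: 18 methyl (2E)-5-{(2R,3R)-3-[(1S)-1-hydroxyprop-2-en-1-yl]-2-methyloxiran-2-yl}-2-{(1S)-2-[(4-methoxybenzyl)oxy]-1-[(triethylsilyl)oxy]ethyl}pent-2-enoate; 19 2-(bromomethyl)acrylic acid
Product: 20 2-(bromomethyl)acrylate ester of 18 at the C6 oxygen
Conditions: dicyclohexylcarbodiimide, DMAP (5 mol %), CH2Cl2, 0 °C
Reagents that add atoms: none
Why: Steglich esterification of the only free hydroxyl under conditions mild enough for the allylic bromide; C6 keeps its configuration.

Step 13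
Reactants: 20 2-(bromomethyl)acrylate ester of 18
Product: 21 methyl (2E)-5-{(2R,3R)-3-[(2S)-4-(bromomethyl)-5-oxo-2,5-dihydrofuran-2-yl]-2-methyloxiran-2-yl}-2-{(1S)-2-[(4-methoxybenzyl)oxy]-1-[(triethylsilyl)oxy]ethyl}pent-2-enoate
Conditions: second-generation Hoveyda–Grubbs catalyst RuCl2(H2IMes)(=CH-C6H4-2-OiPr) (10 mol %), toluene, 80 °C
Reagents that add atoms: none
Why: Ring-closing metathesis of an allylic acrylate to a butenolide; the catalyst should load on the C7 vinyl group and close onto the 1,1-disubstituted acrylate, while the trisubstituted enoate is inert.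

Step 14
Reactants: 21 the 3-(bromomethyl)butenolide 4-methoxybenzyl ether
Product: 22 methyl (2E)-5-{(2R,3R)-3-[(2S)-4-(bromomethyl)-5-oxo-2,5-dihydrofuran-2-yl]-2-methyloxiran-2-yl}-2-{(1S)-2-hydroxy-1-[(triethylsilyl)oxy]ethyl}pent-2-enoate
Conditions: DDQ, CH2Cl2/pH 7 buffer, 0 °C
Reagents that add atoms: none
Why: Oxidative cleavage of the 4-methoxybenzyl ether under neutral conditions that leave the silyl ether, epoxide and allylic bromide untouched.

Step 15
Reactants: 22 the primary alcohol
Product: 23 methyl (2E)-5-{(2R,3R)-3-[(2S)-4-(bromomethyl)-5-oxo-2,5-dihydrofuran-2-yl]-2-methyloxiran-2-yl}-2-{(1S)-2-oxo-1-[(triethylsilyl)oxy]ethyl}pent-2-enoate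
Conditions: Dess–Martin periodinane, NaHCO3, CH2Cl2, 0 °C; used at once
Reagents that add atoms: none
Why: Dess–Martin oxidation under buffered, base-free conditions should give the α-silyloxy aldehyde without epimerising C9 or moving the C1=C10 double bond.

Step 16
Reactants: 23 the C8 aldehyde carrying the 3-(bromomethyl)butenolide
Product: 25 methyl (4R,5R,6S,7R,8R,9S)-4,5-epoxy-8-hydroxy-9-[(triethylsilyl)oxy]germacra-1(10),11(13)-dien-12,6-olid-14-oate, via allylchromium dichloride 24 (not isolated)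
Conditions: CrCl2 (10 equiv), THF, rt, slow addition of 23 to a final 0.001 mol/L; aqueous work-up
Reagents that add atoms: none
Why: Two equivalents of CrCl2 insert into the allylic C13–Br bond to give the allylchromium 24, which adds through its γ-carbon C7 to the C8 aldehyde in a closed six-membered chair transition state (Cr–O=C8···C7=C11–C13) and thereby moves the double bond to C11=C13. The closest known reaction type is the intramolecular Nozaki–Hiyama–Kishi allylation of aldehydes by 2-(bromomethyl)acrylate-type bromides, used to close carbocycles fused to α-methylene lactones. The ten-membered ring is closed in a 10-exo-trig mode at the aldehyde by SE2' attack of the allyl unit, whose C11=C13 bond ends up exocyclic. C7 is controlled by C6: the planar butenolide should be attacked on the face opposite to the C5 epoxide substituent, which gives the trans-fused lactone (7R). C8 is controlled by the chair transition state, in which the ring-locked allyl geometry (C6 trans to C13, an E-crotyl-type reagent) puts C6 and C9 pseudo-equatorial and gives the anti relationship (8R), reinforced by Felkin–Anh addition anti to the C9 silyloxy group. The step needs γ- over α-attack (α-attack would give a twelve-membered ring), cyclisation over oligomerisation, and tolerance of epoxide, esters and silyl ether; the cyclic transition state of allylchromium reagents, high dilution and the chemoselectivity of divalent chromium should secure these.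

Step 17
Reactants: 26 (2E)-2-methylbut-2-en-1-ol
Product: 27 (2R,3R)-(2,3-dimethyloxiran-2-yl)methanol
Conditions: Ti(OiPr)4 (10 mol %), (2S,3S)-(−)-diethyl tartrate (12 mol %), t-BuOOH, 4 Å molecular sieves, CH2Cl2, −20 °C
Reagents that add atoms: tert-butyl hydroperoxide, CC(C)(C)OO
Why: Sharpless asymmetric epoxidation; the (−)-tartrate should deliver oxygen to the alkene face that gives the (2R,3R)-epoxy alcohol.

Step 18
Reactants: 27 (2R,3R)-(2,3-dimethyloxiran-2-yl)methanol
Product: 28 (2S,3R)-2,3-dimethyloxirane-2-carboxylic acid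
Conditions: RuCl3 hydrate (2 mol %), NaIO4, CCl4/MeCN/H2O, rt
Reagents that add atoms: water, O; sodium periodate, [Na+].[O-]I(=O)(=O)=O
Why: Ruthenium tetroxide-catalysed oxidation of a primary alcohol to the acid leaves the epoxide and both stereocentres untouched (only the descriptor at C2 changes).

Step 19
Reactants: 28 (2S,3R)-2,3-dimethyloxirane-2-carboxylic acid
Product: 29 (2R,3S)-3-chloro-2-hydroxy-2-methylbutanoic acid
Conditions: HCl (4 mol/L in 1,4-dioxane), Et2O, 0 °C
Reagents that add atoms: hydrogen chloride, Cl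
Why: Acid-promoted SN2 opening of a glycidic acid; chloride should attack the secondary β-carbon C3 with inversion, because the quaternary C2 is hindered and deactivated by the carboxyl group and so keeps its configuration.

Step 20
Reactants: 29 (2R,3S)-3-chloro-2-hydroxy-2-methylbutanoic acid
Product: 31 (2R,3S)-3-chloro-2-methyl-2-[(triethylsilyl)oxy]butanoic acid, via bis-silylated acid 30 (not isolated)
Conditions: Et3SiOTf (2.2 equiv), 2,6-lutidine, CH2Cl2, −78 → 0 °C; then H2O/THF, rt
Reagents that add atoms: triethylsilyl trifluoromethanesulfonate, CC[Si](CC)(CC)OS(=O)(=O)C(F)(F)F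
Why: Exhaustive silylation followed by selective hydrolysis of the labile silyl ester, which leaves the hindered tertiary silyl ether in place.

Step 21
Reactants: 25 the macrocyclic C8 alcohol; 31 (2R,3S)-3-chloro-2-methyl-2-[(triethylsilyl)oxy]butanoic acid
Product: 33 C8 ester of 25 with acid 31 (bis-triethylsilyl ether), via mixed anhydride 32 (not isolated)
Conditions: 2,4,6-trichlorobenzoyl chloride, Et3N, THF, rt; then 25, DMAP, toluene, rt → 40 °C
Reagents that add atoms: none
Why: Yamaguchi esterification; the acyl group is transferred to the only free hydroxyl (C8), and the acid has no α-hydrogen, so it can neither epimerise nor lose HCl by an E1cB path.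

Step 22
Reactants: 33 the bis-triethylsilyl ether
Product: 34 methyl (4R,5R,6S,7R,8R,9S)-8-{[(2R,3S)-3-chloro-2-hydroxy-2-methylbutanoyl]oxy}-4,5-epoxy-9-hydroxygermacra-1(10),11(13)-dien-12,6-olid-14-oate
Conditions: HF·pyridine, pyridine, THF, 0 °C → rt
Reagents that add atoms: none
Why: Buffered fluoride cleavage of both silyl ethers, under conditions that the epoxide, the α-methylene lactone and the alkyl chloride should tolerate.

Step 23
Reactants: 34 the C9 alcohol
Product: 35 the target CNP0185503.4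
Conditions: Ac2O, pyridine, DMAP (cat.), CH2Cl2, 0 °C
Reagents that add atoms: acetic anhydride, CC(=O)OC(C)=O
Why: Acetylation of the secondary C9 alcohol; the tertiary hydroxyl α to the side-chain ester is too hindered to react under these conditions.

Compound list
1 | geranyl acetate, (2E)-3,7-dimethylocta-2,6-dien-1-yl acetate | CC(=O)OC/C=C(\C)CCC=C(C)C | starting material
2 | secondary ozonide of 1 at the 6,7-alkene | CC(=O)OC/C=C(\C)CCC1OOC(C)(C)O1 | intermediate
3 | (2E)-3-methyl-6-oxohex-2-en-1-yl acetate | CC(=O)OC/C=C(\C)CCC=O | intermediate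
4 | (2E)-3-methylhept-2-en-6-yn-1-yl acetate | CC(=O)OC/C=C(\C)CCC#C | intermediate
5 | (2E)-3-methylhept-2-en-6-yn-1-ol | OC/C=C(\C)CCC#C | intermediate
6 | 2-chloro-N-methoxy-N-methylacetamide | CON(C)C(=O)CCl | starting material
7 | 4-methoxybenzyl alcohol | COc1ccc(CO)cc1 | starting material
8 | N-methoxy-2-[(4-methoxybenzyl)oxy]-N-methylacetamide | COc1ccc(COCC(=O)N(C)OC)cc1 | intermediate
9 | dilithium salt of 5 (lithium alkoxide and lithium acetylide) | [Li]OC/C=C(\C)CCC#C[Li] | intermediate
10 | (7E)-9-hydroxy-1-[(4-methoxybenzyl)oxy]-7-methylnon-7-en-3-yn-2-one | COc1ccc(COCC(=O)C#CCC/C(C)=C/CO)cc1 | intermediate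
11 | (2E,8S)-9-[(4-methoxybenzyl)oxy]-3-methylnon-2-en-6-yne-1,8-diol | COc1ccc(COC[C@@H](O)C#CCC/C(C)=C/CO)cc1 | intermediate
12 | alkenylmagnesium chloride from 11 (MgCl on C10 cis to H1, both hydroxyls as chloromagnesium alkoxides) | COc1ccc(COC[C@@H](O[Mg]Cl)/C([Mg]Cl)=C\CC/C(C)=C/CO[Mg]Cl)cc1 | intermediate
13 | (2E,6E,8R)-7-iodo-9-[(4-methoxybenzyl)oxy]-3-methylnona-2,6-diene-1,8-diol | COc1ccc(COC[C@@H](O)/C(I)=C\CC/C(C)=C/CO)cc1 | intermediate
14 | methyl (2E,6E)-8-hydroxy-2-{(1S)-1-hydroxy-2-[(4-methoxybenzyl)oxy]ethyl}-6-methylocta-2,6-dienoate | COc1ccc(COC[C@@H](O)/C(C(=O)OC)=C\CC/C(C)=C/CO)cc1 | intermediate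
15 | methyl (2E,6E)-2-{(1S)-1-hydroxy-2-[(4-methoxybenzyl)oxy]ethyl}-6-methyl-8-oxoocta-2,6-dienoate | COc1ccc(COC[C@@H](O)/C(C(=O)OC)=C\CC/C(C)=C/C=O)cc1 | intermediate
16 | methyl (2E,6E)-2-{(1S)-2-[(4-methoxybenzyl)oxy]-1-[(triethylsilyl)oxy]ethyl}-6-methyl-8-oxoocta-2,6-dienoate | COc1ccc(COC[C@@H](O[Si](CC)(CC)CC)/C(C(=O)OC)=C\CC/C(C)=C/C=O)cc1 | intermediate
17 | methyl (2E,6E,8S)-8-hydroxy-2-{(1S)-2-[(4-methoxybenzyl)oxy]-1-[(triethylsilyl)oxy]ethyl}-6-methyldeca-2,6,9-trienoate | COc1ccc(COC[C@@H](O[Si](CC)(CC)CC)/C(C(=O)OC)=C\CC/C(C)=C/[C@@H](O)C=C)cc1 | intermediate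
18 | methyl (2E)-5-{(2R,3R)-3-[(1S)-1-hydroxyprop-2-en-1-yl]-2-methyloxiran-2-yl}-2-{(1S)-2-[(4-methoxybenzyl)oxy]-1-[(triethylsilyl)oxy]ethyl}pent-2-enoate | COc1ccc(COC[C@@H](O[Si](CC)(CC)CC)/C(C(=O)OC)=C\CC[C@@]2(C)O[C@@H]2[C@@H](O)C=C)cc1 | intermediate
19 | 2-(bromomethyl)acrylic acid | C=C(CBr)C(=O)O | starting material
20 | 2-(bromomethyl)acrylate ester of 18 at the C6 oxygen | COc1ccc(COC[C@@H](O[Si](CC)(CC)CC)/C(C(=O)OC)=C\CC[C@@]2(C)O[C@@H]2[C@@H](OC(=O)C(=C)CBr)C=C)cc1 | intermediate
21 | methyl (2E)-5-{(2R,3R)-3-[(2S)-4-(bromomethyl)-5-oxo-2,5-dihydrofuran-2-yl]-2-methyloxiran-2-yl}-2-{(1S)-2-[(4-methoxybenzyl)oxy]-1-[(triethylsilyl)oxy]ethyl}pent-2-enoate | COc1ccc(COC[C@@H](O[Si](CC)(CC)CC)/C(C(=O)OC)=C\CC[C@@]2(C)O[C@@H]2[C@H]3OC(=O)C(CBr)=C3)cc1 | intermediate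
22 | methyl (2E)-5-{(2R,3R)-3-[(2S)-4-(bromomethyl)-5-oxo-2,5-dihydrofuran-2-yl]-2-methyloxiran-2-yl}-2-{(1S)-2-hydroxy-1-[(triethylsilyl)oxy]ethyl}pent-2-enoate | OC[C@@H](O[Si](CC)(CC)CC)/C(C(=O)OC)=C\CC[C@@]1(C)O[C@@H]1[C@H]1OC(=O)C(CBr)=C1 | intermediate
23 | methyl (2E)-5-{(2R,3R)-3-[(2S)-4-(bromomethyl)-5-oxo-2,5-dihydrofuran-2-yl]-2-methyloxiran-2-yl}-2-{(1S)-2-oxo-1-[(triethylsilyl)oxy]ethyl}pent-2-enoate | O=C[C@@H](O[Si](CC)(CC)CC)/C(C(=O)OC)=C\CC[C@@]1(C)O[C@@H]1[C@H]1OC(=O)C(CBr)=C1 | intermediate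
24 | allylchromium dichloride from 23 (CrCl2 on C13) | O=C[C@@H](O[Si](CC)(CC)CC)/C(C(=O)OC)=C\CC[C@@]1(C)O[C@@H]1[C@H]1OC(=O)C(C[Cr](Cl)Cl)=C1 | intermediate
25 | methyl (4R,5R,6S,7R,8R,9S)-4,5-epoxy-8-hydroxy-9-[(triethylsilyl)oxy]germacra-1(10),11(13)-dien-12,6-olid-14-oate (C2 and C9 cis on C1=C10) | C=C1C(=O)O[C@H]2[C@H]1[C@@H](O)[C@@H](O[Si](CC)(CC)CC)/C(C(=O)OC)=C\CC[C@@]1(C)O[C@H]21 | intermediate
26 | (2E)-2-methylbut-2-en-1-ol (tiglyl alcohol) | C/C=C(\C)CO | starting material
27 | (2R,3R)-(2,3-dimethyloxiran-2-yl)methanol | OC[C@@]1(C)O[C@@H]1C | intermediate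
28 | (2S,3R)-2,3-dimethyloxirane-2-carboxylic acid | OC(=O)[C@@]1(C)O[C@@H]1C | intermediate
29 | (2R,3S)-3-chloro-2-hydroxy-2-methylbutanoic acid | OC(=O)[C@@](C)(O)[C@H](C)Cl | intermediate
30 | triethylsilyl (2R,3S)-3-chloro-2-methyl-2-[(triethylsilyl)oxy]butanoate | CC[Si](CC)(CC)OC(=O)[C@@](C)(O[Si](CC)(CC)CC)[C@H](C)Cl | intermediate
31 | (2R,3S)-3-chloro-2-methyl-2-[(triethylsilyl)oxy]butanoic acid | OC(=O)[C@@](C)(O[Si](CC)(CC)CC)[C@H](C)Cl | intermediate
32 | mixed anhydride of 31 with 2,4,6-trichlorobenzoic acid | Clc1cc(Cl)c(C(=O)OC(=O)[C@@](C)(O[Si](CC)(CC)CC)[C@H](C)Cl)c(Cl)c1 | intermediate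
33 | C8 ester of 25 with 31: 8-O-acyl, 9-O-triethylsilyl, side-chain O-triethylsilyl; ring configuration spatially as in 25 | C=C1C(=O)O[C@H]2[C@H]1[C@@H](OC(=O)[C@@](C)(O[Si](CC)(CC)CC)[C@H](C)Cl)[C@@H](O[Si](CC)(CC)CC)/C(C(=O)OC)=C\CC[C@@]1(C)O[C@H]21 | intermediate
34 | methyl (4R,5R,6S,7R,8R,9S)-8-{[(2R,3S)-3-chloro-2-hydroxy-2-methylbutanoyl]oxy}-4,5-epoxy-9-hydroxygermacra-1(10),11(13)-dien-12,6-olid-14-oate | C=C1C(=O)O[C@H]2[C@H]1[C@@H](OC(=O)[C@@](C)(O)[C@H](C)Cl)[C@@H](O)/C(C(=O)OC)=C\CC[C@@]1(C)O[C@H]21 | intermediate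
35 | CNP0185503.4: methyl (4R,5R,6S,7R,8R,9S)-9-acetoxy-8-{[(2R,3S)-3-chloro-2-hydroxy-2-methylbutanoyl]oxy}-4,5-epoxygermacra-1(10),11(13)-dien-12,6-olid-14-oate | C=C1C(=O)O[C@H]2[C@H]1[C@@H](OC(=O)[C@@](C)(O)[C@H](C)Cl)[C@@H](OC(C)=O)/C(C(=O)OC)=C\CC[C@@]1(C)O[C@H]21 | target

Total step count: 23.
Longest linear sequence: 18 steps (steps 1, 2, 4 to 16 and 21 to 23, from geranyl acetate).

Steps most likely to fail, with fallbacks

Step 16 (macrocyclisation). The chain may oligomerise, the allylchromium may be protonated before it cyclises, or the aldehyde may add on the lactone face syn to C5 and give the cis-fused ring. The fallback sets out from 21 and returns to 25; it replaces the transient chromium reagent by an isolable allylboronate. Palladium-catalysed borylation of the allylic bromide of 21 (B2pin2, Pd2(dba)3, THF, 50 °C) should give the pinacol allylboronate F1. DDQ (CH2Cl2, pH 7 buffer) should then free the primary alcohol F2, and Dess–Martin periodinane should give the aldehyde F3. Heating F3 in toluene at high dilution (80 °C) should close the ring by intramolecular allylboration through the same chair transition state, and hydrolysis of the borate on work-up returns 25.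

Step 13 (ring-closing metathesis). Ring closure onto the electron-poor 1,1-disubstituted alkene may be slower than catalyst decay, and the allylic bromide may be lost on the way. The fallback sets out from 18 and returns to 21. Acylation of 18 with acryloyl chloride (i-Pr2NEt, CH2Cl2, −20 °C) gives the acrylate F4, which as an unhindered acrylate should close readily with the second-generation Grubbs catalyst RuCl2(=CHPh)(H2IMes)(PCy3) to the butenolide F5. A Morita–Baylis–Hillman reaction with aqueous formaldehyde (imidazole, THF/H2O) then places the hydroxymethyl group on C11 to give the 3-(hydroxymethyl)butenolide F6, and an Appel bromination (CBr4, PPh3, CH2Cl2, 0 °C) returns 21.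

Step 10 (vinylation). Enantioface selection may be eroded by uncatalysed addition or by residual magnesium salts, which would give the C6 epimer and, after step 11, the wrong epoxide. The fallback sets out from 16 and returns to 17; it introduces the vinyl group as an alkyne. A ProPhenol–Me2Zn-catalysed addition of ethynyltrimethylsilane to 16 (ligand enantiomer chosen for Si-face delivery, toluene, 0 °C) should give the silylated propargylic alcohol F7. K2CO3 in MeOH removes the silyl group to give the terminal propargylic alcohol F8, and semi-hydrogenation over Lindlar catalyst (Pd on CaCO3 poisoned with Pb(OAc)2, quinoline, H2, EtOAc) returns 17.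

Further compounds
F1 | step 16 | pinacol allylboronate, the analogue of 21 with CH2B(pin) in place of CH2Br | COc1ccc(COC[C@@H](O[Si](CC)(CC)CC)/C(C(=O)OC)=C\CC[C@@]2(C)O[C@@H]2[C@H]2OC(=O)C(CB3OC(C)(C)C(C)(C)O3)=C2)cc1
F2 | step 16 | primary alcohol, the analogue of 22 with CH2B(pin) in place of CH2Br | OC[C@@H](O[Si](CC)(CC)CC)/C(C(=O)OC)=C\CC[C@@]1(C)O[C@@H]1[C@H]1OC(=O)C(CB2OC(C)(C)C(C)(C)O2)=C1
F3 | step 16 | aldehyde, the analogue of 23 with CH2B(pin) in place of CH2Br | O=C[C@@H](O[Si](CC)(CC)CC)/C(C(=O)OC)=C\CC[C@@]1(C)O[C@@H]1[C@H]1OC(=O)C(CB2OC(C)(C)C(C)(C)O2)=C1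
F4 | step 13 | acrylate ester of 18 at the C6 oxygen | COc1ccc(COC[C@@H](O[Si](CC)(CC)CC)/C(C(=O)OC)=C\CC[C@@]2(C)O[C@@H]2[C@@H](OC(=O)C=C)C=C)cc1
F5 | step 13 | butenolide without a substituent on C11, the analogue of 21 lacking CH2Br | COc1ccc(COC[C@@H](O[Si](CC)(CC)CC)/C(C(=O)OC)=C\CC[C@@]2(C)O[C@@H]2[C@H]2OC(=O)C=C2)cc1
F6 | step 13 | 3-(hydroxymethyl)butenolide, the analogue of 21 with CH2OH in place of CH2Br | COc1ccc(COC[C@@H](O[Si](CC)(CC)CC)/C(C(=O)OC)=C\CC[C@@]2(C)O[C@@H]2[C@H]2OC(=O)C(CO)=C2)cc1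
F7 | step 10 | trimethylsilyl propargylic alcohol, (8R) by descriptor and spatially as 17, with C≡C–SiMe3 in place of the vinyl group | COc1ccc(COC[C@@H](O[Si](CC)(CC)CC)/C(C(=O)OC)=C\CC/C(C)=C/[C@@H](O)C#C[Si](C)(C)C)cc1
F8 | step 10 | terminal propargylic alcohol, the analogue of 17 with ethynyl in place of vinyl | COc1ccc(COC[C@@H](O[Si](CC)(CC)CC)/C(C(=O)OC)=C\CC/C(C)=C/[C@@H](O)C#C)cc1
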